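The target is cut at the two aryl C–O bonds of ring C that flank C4'–O4': the ring-B oxygen O5' at C5' and the methoxy oxygen at C3'. Both are traced to the two equivalent bromines of a 2,6-dibromophenyl ether of the C8 carbinol, so no regiochemistry has to be controlled. In one copper-mediated operation the C7 alkoxide closes dioxane ring B on one bromine with retention at C7 and C8, and methoxide then replaces the other. The precursor is the threo (7R,8R) 1-aryl-2-aryloxypropan-1-ol with a free C7 hydroxyl, a dibromo ring C and the future side-chain carbon masked as a dioxolane, assembled from ethyl (S)-lactate.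

Key step: step 6

Remark: lignan numbering is used for atoms (ring A = 3,4,5-trimethoxyphenyl, C7 = benzylic carbon, C8 = methyl-bearing carbon, ring B = dioxane, ring C = benzo ring with primed atoms; O4' sits on C8, O5' on C7). In benzodioxine names O1 is the oxygen on the aryl-bearing C2.

Step 1
Reactants: 1 ethyl (S)-lactate; 2 3,5-dibromo-4-hydroxybenzaldehyde
Product: 3 ethyl (R)-2-(2,6-dibromo-4-formylphenoxy)propanoate
Conditions: PPh3, DIAD, THF, 0 °C to rt
Reagents that add atoms: none
Why: Mitsunobu etherification, in which the acidic phenol protonates the betaine and its phenoxide displaces the oxyphosphonium of the activated α-ester carbinol by SN2 with inversion, turning the (S) centre into the (R) configuration needed at C8.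

Step 2
Reactants: 3 ethyl (R)-2-(2,6-dibromo-4-formylphenoxy)propanoate
Product: 4 ethyl (R)-2-[2,6-dibromo-4-(1,3-dioxolan-2-yl)phenoxy]propanoate
Conditions: ethylene glycol, p-TsOH (cat.), toluene, reflux, Dean–Stark
Reagents that add atoms: ethylene glycol, OCCO
Why: Acid-catalysed acetalisation with azeotropic removal of water, which masks the aldehyde against the organomagnesium and hydride reagents to come and leaves ring C without a para acceptor.

Step 3
Reactants: 4 ethyl (R)-2-[2,6-dibromo-4-(1,3-dioxolan-2-yl)phenoxy]propanoate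
Product: 5 (R)-2-[2,6-dibromo-4-(1,3-dioxolan-2-yl)phenoxy]-N-methoxy-N-methylpropanamide
Conditions: MeNH(OMe)·HCl, i-PrMgCl (premixed), THF, −20 °C; then 4, −20 to 0 °C; aq. NH4Cl
Reagents that add atoms: N,O-dimethylhydroxylamine hydrochloride, CNOC.Cl
Why: Weinreb amide formation by aminolysis of the ester with the preformed chloromagnesium amide, so that no free i-PrMgCl meets the aryl bromides and the weakly basic amide should leave C8 untouched.

Step 4
Reactants: 5 (R)-2-[2,6-dibromo-4-(1,3-dioxolan-2-yl)phenoxy]-N-methoxy-N-methylpropanamide; 6 5-bromo-1,2,3-trimethoxybenzene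
Product: 8 (R)-2-[2,6-dibromo-4-(1,3-dioxolan-2-yl)phenoxy]-1-(3,4,5-trimethoxyphenyl)propan-1-one, via 3,4,5-trimethoxyphenylmagnesium bromide 7 (not isolated)
Conditions: 6, Mg, I2 (cat.), THF, 40 °C; then 5, THF, −20 to 0 °C; aq. NH4Cl
Reagents that add atoms: none
Why: Grignard addition to a Weinreb amide, whose chelated tetrahedral magnesium intermediate survives until the quench and so excludes over-addition, while at low temperature acylation should outpace bromine–magnesium exchange at ring C and deprotonation at C8.

Step 5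
Reactants: 8 (R)-2-[2,6-dibromo-4-(1,3-dioxolan-2-yl)phenoxy]-1-(3,4,5-trimethoxyphenyl)propan-1-one
Product: 9 (1R,2R)-2-[2,6-dibromo-4-(1,3-dioxolan-2-yl)phenoxy]-1-(3,4,5-trimethoxyphenyl)propan-1-ol
Conditions: LiBH(s-Bu)3, THF, −78 °C; aq. NH4Cl
Reagents that add atoms: none
Why: Felkin–Anh (polar) controlled ketone reduction, in which the hindered, weakly basic 2,6-dibromoaryloxy oxygen should not chelate lithium, so the bulky hydride attacks anti to the C8–OAr bond and past the C8 hydrogen, setting C7 as R (threo).

Step 6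
Reactants: 9 (1R,2R)-2-[2,6-dibromo-4-(1,3-dioxolan-2-yl)phenoxy]-1-(3,4,5-trimethoxyphenyl)propan-1-ol
Product: 11 2-[(2R,3R)-5-methoxy-3-methyl-2-(3,4,5-trimethoxyphenyl)-2,3-dihydro-1,4-benzodioxin-7-yl]-1,3-dioxolane, via 5-bromobenzodioxane acetal 10 (not isolated)
Conditions: CuI (10 mol %), 3,4,7,8-tetramethyl-1,10-phenanthroline (20 mol %), Cs2CO3, toluene, 110 °C, argon; then NaOMe in MeOH, DMF, 110 °C, same vessel
Reagents that add atoms: sodium methoxide, C[O-].[Na+]
Why: Cs2CO3 deprotonates the C7 hydroxyl, the alkoxide binds monovalent copper, oxidative addition into one of the two equivalent ortho C–Br bonds gives a trivalent-copper aryl alkoxide, and reductive elimination forms O5'–C5'; methoxide then passes through the same cycle at the remaining C3'–Br bond. The closest known reactions are the Ullmann-type intramolecular O-arylation of alcohols to 1,4-benzodioxanes and the copper-catalysed methoxylation of aryl bromides with NaOMe, run here one after the other in one vessel. Ring B closes in a six-membered mode by attack of the tethered O7 on C5' (ring atoms O5', C7, C8, O4', C4', C5'). No stereocentre is created: neither the C7–O nor the C8–O bond is broken, so the threo (7R,8R) configuration of 9 is carried unchanged into the trans-2,3-disubstituted ring. The step needs ring closure to outrun methoxylation, aryl migration between the two oxygens (Smiles rearrangement) and expulsion of the phenoxide by the alkoxide; this is secured by the local symmetry of the dibromoarene (either bromine gives the same product), by the intramolecular six-ring closure being faster than any intermolecular coupling, by adding NaOMe only once 9 is consumed, and by the acetal, which leaves ring C without a para acceptor.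

Step 7
Reactants: 11 2-[(2R,3R)-5-methoxy-3-methyl-2-(3,4,5-trimethoxyphenyl)-2,3-dihydro-1,4-benzodioxin-7-yl]-1,3-dioxolane
Product: 12 (2R,3R)-5-methoxy-3-methyl-2-(3,4,5-trimethoxyphenyl)-2,3-dihydro-1,4-benzodioxine-7-carbaldehyde
Conditions: 1 M aq. HCl, THF, rt
Reagents that add atoms: water, O
Why: Acid-catalysed acetal hydrolysis, to which the benzodioxane ring, the aryl methyl ethers and both stereocentres should be inert in dilute acid at room temperature.

Step 8
Reactants: 12 (2R,3R)-5-methoxy-3-methyl-2-(3,4,5-trimethoxyphenyl)-2,3-dihydro-1,4-benzodioxine-7-carbaldehyde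
Product: 13 ethyl (E)-3-[(2R,3R)-5-methoxy-3-methyl-2-(3,4,5-trimethoxyphenyl)-2,3-dihydro-1,4-benzodioxin-7-yl]prop-2-enoate
Conditions: triethyl phosphonoacetate, NaH, THF, 0 °C to rt
Reagents that add atoms: triethyl phosphonoacetate, CCOC(=O)CP(=O)(OCC)OCC
Why: Horner–Wadsworth–Emmons olefination, in which the stabilised phosphonate anion adds reversibly to the aryl aldehyde and eliminates through the anti oxaphosphetane, which should give the E enoate.

Step 9
Reactants: 13 ethyl (E)-3-[(2R,3R)-5-methoxy-3-methyl-2-(3,4,5-trimethoxyphenyl)-2,3-dihydro-1,4-benzodioxin-7-yl]prop-2-enoate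
Product: 14 (E)-3-[(2R,3R)-5-methoxy-3-methyl-2-(3,4,5-trimethoxyphenyl)-2,3-dihydro-1,4-benzodioxin-7-yl]prop-2-en-1-ol
Conditions: i-Bu2AlH, CH2Cl2, −78 to 0 °C; aq. potassium sodium tartrate
Reagents that add atoms: none
Why: 1,2-Reduction of the α,β-unsaturated ester by i-Bu2AlH at low temperature, where the aluminium hydride attacks the carbonyl and not the conjugated alkene, so the E double bond and both stereocentres are kept.

Compound list
1 | ethyl (S)-lactate | CCOC(=O)[C@H](C)O | starting material
2 | 3,5-dibromo-4-hydroxybenzaldehyde | O=Cc1cc(Br)c(O)c(Br)c1 | starting material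
3 | ethyl (R)-2-(2,6-dibromo-4-formylphenoxy)propanoate | CCOC(=O)[C@@H](C)Oc1c(Br)cc(C=O)cc1Br | intermediate
4 | ethyl (R)-2-[2,6-dibromo-4-(1,3-dioxolan-2-yl)phenoxy]propanoate | CCOC(=O)[C@@H](C)Oc1c(Br)cc(C2OCCO2)cc1Br | intermediate
5 | (R)-2-[2,6-dibromo-4-(1,3-dioxolan-2-yl)phenoxy]-N-methoxy-N-methylpropanamide | CON(C)C(=O)[C@@H](C)Oc1c(Br)cc(C2OCCO2)cc1Br | intermediate
6 | 5-bromo-1,2,3-trimethoxybenzene | COc1cc(Br)cc(OC)c1OC | starting material
7 | 3,4,5-trimethoxyphenylmagnesium bromide | COc1cc([Mg]Br)cc(OC)c1OC | intermediate (not isolated)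
8 | (R)-2-[2,6-dibromo-4-(1,3-dioxolan-2-yl)phenoxy]-1-(3,4,5-trimethoxyphenyl)propan-1-one | COc1cc(C(=O)[C@@H](C)Oc2c(Br)cc(C3OCCO3)cc2Br)cc(OC)c1OC | intermediate
9 | (1R,2R)-2-[2,6-dibromo-4-(1,3-dioxolan-2-yl)phenoxy]-1-(3,4,5-trimethoxyphenyl)propan-1-ol | COc1cc([C@@H](O)[C@@H](C)Oc2c(Br)cc(C3OCCO3)cc2Br)cc(OC)c1OC | intermediate
10 | 2-[(2R,3R)-5-bromo-3-methyl-2-(3,4,5-trimethoxyphenyl)-2,3-dihydro-1,4-benzodioxin-7-yl]-1,3-dioxolane | COc1cc([C@H]2Oc3cc(C4OCCO4)cc(Br)c3O[C@@H]2C)cc(OC)c1OC | intermediate (not isolated)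
11 | 2-[(2R,3R)-5-methoxy-3-methyl-2-(3,4,5-trimethoxyphenyl)-2,3-dihydro-1,4-benzodioxin-7-yl]-1,3-dioxolane | COc1cc([C@H]2Oc3cc(C4OCCO4)cc(OC)c3O[C@@H]2C)cc(OC)c1OC | intermediate
12 | (2R,3R)-5-methoxy-3-methyl-2-(3,4,5-trimethoxyphenyl)-2,3-dihydro-1,4-benzodioxine-7-carbaldehyde | COc1cc([C@H]2Oc3cc(C=O)cc(OC)c3O[C@@H]2C)cc(OC)c1OC | intermediate
13 | ethyl (E)-3-[(2R,3R)-5-methoxy-3-methyl-2-(3,4,5-trimethoxyphenyl)-2,3-dihydro-1,4-benzodioxin-7-yl]prop-2-enoate | COc1cc([C@H]2Oc3cc(/C=C/C(=O)OCC)cc(OC)c3O[C@@H]2C)cc(OC)c1OC | intermediate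
14 | (E)-3-[(2R,3R)-5-methoxy-3-methyl-2-(3,4,5-trimethoxyphenyl)-2,3-dihydro-1,4-benzodioxin-7-yl]prop-2-en-1-ol | COc1cc([C@H]2Oc3cc(/C=C/CO)cc(OC)c3O[C@@H]2C)cc(OC)c1OC | target

Total step count: 9. Longest linear sequence: 9 steps (1 to 14; the arylmagnesium reagent 7 is made in the flask within step 4).

Steps most likely to fail

Step 6. Oxidative addition at the hindered, electron-rich C–Br bond may be slow, so that alkoxide-induced loss of the dibromophenoxide or O-to-O aryl migration competes with ring closure; in the second stage reductive loss of bromine may compete with methoxylation. Fallback: setting out from 9, the two C–O bonds are made in two separate palladium-catalysed operations instead of one copper pot. Intramolecular etherification on zerovalent palladium (Pd(OAc)2, 2-(di-tert-butylphosphino)-1,1'-binaphthyl, Cs2CO3, toluene, 70 °C) should give bromide 10, which is isolated. Methoxylation of 10 (Pd2(dba)3, t-BuBrettPhos, MeOH, NaOt-Bu, 1,4-dioxane, 50 °C) comes back to the route at 11. No compound outside the list is made (F0).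

Step 5. Hydride delivery may show poor facial selectivity if the chelated transition state competes with the polar Felkin–Anh one, and C8 may erode through enolisation. Fallback: setting out from 8, the ketone is reduced under neutral conditions that favour or at least tolerate the other face (Zn(BH4)2, Et2O, −20 °C) and the diastereomers are separated. The erythro alcohol (1S,2R)-2-[2,6-dibromo-4-(1,3-dioxolan-2-yl)phenoxy]-1-(3,4,5-trimethoxyphenyl)propan-1-ol F1 is then inverted at C7 by a Mitsunobu reaction with 4-nitrobenzoic acid (PPh3, DIAD, THF) to (1R,2R)-2-[2,6-dibromo-4-(1,3-dioxolan-2-yl)phenoxy]-1-(3,4,5-trimethoxyphenyl)propyl 4-nitrobenzoate F2. Methanolysis of F2 (K2CO3 cat., MeOH, rt) comes back to the route at 9.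

Step 1. SN2 capture of the lactate oxyphosphonium by the hindered, weakly nucleophilic 2,6-dibromophenoxide may be slow, so that alkylation of the reduced azodicarboxylate or elimination takes over. Fallback: setting out from 1, the alcohol is converted with retention into ethyl (S)-2-(trifluoromethylsulfonyloxy)propanoate F3 (Tf2O, 2,6-lutidine, CH2Cl2, −78 °C). Displacement of the triflate by the potassium phenoxide of 2 (K2CO3, MeCN, 0 °C to rt) proceeds with inversion and comes back to the route at 3.

Further compounds
F0 | step 6 | none | none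
F1 | step 5 | (1S,2R)-2-[2,6-dibromo-4-(1,3-dioxolan-2-yl)phenoxy]-1-(3,4,5-trimethoxyphenyl)propan-1-ol | COc1cc([C@H](O)[C@@H](C)Oc2c(Br)cc(C3OCCO3)cc2Br)cc(OC)c1OC
F2 | step 5 | (1R,2R)-2-[2,6-dibromo-4-(1,3-dioxolan-2-yl)phenoxy]-1-(3,4,5-trimethoxyphenyl)propyl 4-nitrobenzoate | COc1cc([C@@H](OC(=O)c2ccc(cc2)[N+](=O)[O-])[C@@H](C)Oc2c(Br)cc(C3OCCO3)cc2Br)cc(OC)c1OC
F3 | step 1 | ethyl (S)-2-(trifluoromethylsulfonyloxy)propanoate | CCOC(=O)[C@H](C)OS(=O)(=O)C(F)(F)F
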